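## Retrosynthetic overview

1. Target 20 ⇐ methanolysis of ester 19; the ring B vinyl bromide ⇐ ketone 18 ⇐ hydroboration–oxidation and oxidation of the ring B alkene of 15.
2. trans-Bromohydrin ester 15 ⇐ Mitsunobu inversion of cis-bromohydrin 14 ⇐ hydride reduction of α′-bromoenone 13 ⇐ bromination of dienone 11.
3. 11 ⇐ methyl addition and enone transposition on spiro vinylogous ester 9 ⇐ ring-closing metathesis of 8 (ring B is formed second, onto ring A bought as 1).
4. 8 ⇐ Pd-catalysed decarboxylative asymmetric allylation of enol carbonate 7 (sets the spiro carbon) ⇐ α′-alkylation and O-acylation of 1.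

Assumption: 1, 2 and 5 are purchased, and the allylation follows the usual facial preference of (S)-t-BuPHOX-type ligands (the ligand that gives (S)-2-allyl-2-methylcyclohexanone), which maps onto (R)-8.

The target is a trans-bromohydrin (3S,4S) with bromine cis to the C7 methylene. Hydride reduction of the bromoenone is expected to give the cis isomer, so an inversion at C3 is built in.

## Route

Step 1
Reactants: 1 3-ethoxy-5,5-dimethylcyclohex-2-en-1-one; 2 4-bromo-2-methylbut-1-ene
Product: 4 racemic 3-ethoxy-5,5-dimethyl-6-(3-methylbut-3-en-1-yl)cyclohex-2-en-1-one, via lithium dienolate 3 (not isolated)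
Conditions: LiN(iPr)2, THF, −78 °C; then 2, DMPU, −78 → 23 °C
Reagents that add atoms: 4-bromo-2-methylbut-1-ene (compound 2), C=C(C)CCBr
Why: Kinetic deprotonation of the vinylogous ester occurs at the α′ carbon (C6) and the dienolate is alkylated by the primary bromide (Stork–Danheiser-type enolate alkylation); the new stereocentre is racemic and is erased in step 2.

Step 2
Reactants: 4 racemic 3-ethoxy-5,5-dimethyl-6-(3-methylbut-3-en-1-yl)cyclohex-2-en-1-one; 5 allyl chloroformate
Product: 7 5-ethoxy-3,3-dimethyl-2-(3-methylbut-3-en-1-yl)cyclohexa-1,5-dien-1-yl prop-2-en-1-yl carbonate, via lithium enolate 6 (not isolated)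
Conditions: LiN(iPr)2, TMEDA, THF, −78 °C; then 5, −78 → 0 °C
Reagents that add atoms: allyl chloroformate (compound 5), C=CCOC(Cl)=O
Why: The hindered, fully substituted lithium enolate is acylated on oxygen by the chloroformate (enolate O-acylation), giving the allyl enol carbonate needed for the decarboxylative allylation; no stereocentre remains.

Step 3
Reactants: 7 5-ethoxy-3,3-dimethyl-2-(3-methylbut-3-en-1-yl)cyclohexa-1,5-dien-1-yl prop-2-en-1-yl carbonate
Product: 8 (R)-3-ethoxy-5,5-dimethyl-6-(3-methylbut-3-en-1-yl)-6-(prop-2-en-1-yl)cyclohex-2-en-1-one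
Conditions: Pd2(dba)3 (5 mol %), (S)-(CF3)3-t-BuPHOX (12.5 mol %), toluene, 25 → 40 °C
Reagents that add atoms: none
Why: Decarboxylative asymmetric allylic alkylation (Tsuji allylation): loss of CO2 gives a palladium enolate/allyl pair whose C–C bond formation at C6 occurs on the enolate face dictated by the (S)-PHOX ligand, creating the quaternary stereocentre as (R) (about 85–90% ee expected, raised later by crystallising 15).

Step 4
Reactants: 8 (R)-3-ethoxy-5,5-dimethyl-6-(3-methylbut-3-en-1-yl)-6-(prop-2-en-1-yl)cyclohex-2-en-1-one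
Product: 9 (R)-3-ethoxy-5,5,9-trimethylspiro[5.5]undeca-2,8-dien-1-one
Conditions: second-generation Grubbs catalyst RuCl2(=CHPh)(PCy3)(H2IMes) (5 mol %), CH2Cl2, 40 °C
Reagents that add atoms: none
Why: Ring-closing metathesis of the monosubstituted and 1,1-disubstituted alkenes closes ring B as a trisubstituted cyclohexene with loss of ethene and leaves the quaternary centre untouched.

Step 5
Reactants: 9 (R)-3-ethoxy-5,5,9-trimethylspiro[5.5]undeca-2,8-dien-1-one
Product: 11 (R)-1,5,5,9-tetramethylspiro[5.5]undeca-1,8-dien-3-one, via lithium alkoxide adduct 10 (not isolated)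
Conditions: MeLi, CeCl3, THF, −78 → 0 °C; then 1 M aq. HCl, 23 °C
Reagents that add atoms: methyllithium, [Li]C; water, O
Why: Stork–Danheiser transposition: the organocerium reagent adds 1,2 to the hindered vinylogous-ester carbonyl, and acid then hydrolyses the enol ether and dehydrates the tertiary alcohol to the transposed 3-methyl enone without touching C6.

Step 6
Reactants: 11 (R)-1,5,5,9-tetramethylspiro[5.5]undeca-1,8-dien-3-one
Product: 13 (4S,6S)-4-bromo-1,5,5,9-tetramethylspiro[5.5]undeca-1,8-dien-3-one, via silyl dienol ether 12 (not isolated)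
Conditions: LiN(SiMe3)2, Me3SiCl, THF, −78 °C; then NBS, THF, −78 → 0 °C; then DBU (0.1 equiv), CH2Cl2, 23 °C
Reagents that add atoms: N-bromosuccinimide, BrN1C(=O)CCC1=O
Why: Kinetic α′-deprotonation (as with isophorone) and silylation give the cross-conjugated silyl dienol ether, electrophilic α-bromination puts bromine on C4, and base-mediated epimerisation then settles C4 in the more stable (4S) form, in which bromine is equatorial on the ring A half-chair that keeps the saturated C11 methylene pseudoaxial and the C1 methyl next to the flat sp2 carbon C8, so bromine ends cis to the allylic C7 methylene.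

Step 7
Reactants: 13 (4S,6S)-4-bromo-1,5,5,9-tetramethylspiro[5.5]undeca-1,8-dien-3-one
Product: 14 (3R,4S,6S)-4-bromo-1,5,5,9-tetramethylspiro[5.5]undeca-1,8-dien-3-ol
Conditions: i-Bu2AlH, CH2Cl2, −78 °C
Reagents that add atoms: none
Why: Carbonyl 1,2-reduction by the bulky aluminium hydride occurs from the face opposite the pseudoaxial C5 methyl (equatorial attack) and gives the axial (3R) alcohol cis to the equatorial bromine.

Step 8
Reactants: 14 (3R,4S,6S)-4-bromo-1,5,5,9-tetramethylspiro[5.5]undeca-1,8-dien-3-ol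
Product: 15 (3S,4S,6S)-4-bromo-1,5,5,9-tetramethylspiro[5.5]undeca-1,8-dien-3-yl 4-nitrobenzoate
Conditions: PPh3, DIAD, 4-nitrobenzoic acid, toluene, 0 → 23 °C
Reagents that add atoms: 4-nitrobenzoic acid, OC(=O)c1ccc(cc1)[N+](=O)[O-]
Why: Mitsunobu reaction: the oxyphosphonium of the axial alcohol is displaced by 4-nitrobenzoate in an SN2 process from the open opposite face, so C3 is inverted to (3S) (oxygen now trans to bromine), and the ester also protects the oxygen and gives a crystalline compound for raising the ee.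

Step 9
Reactants: 15 (3S,4S,6S)-4-bromo-1,5,5,9-tetramethylspiro[5.5]undeca-1,8-dien-3-yl 4-nitrobenzoate
Product: 17 (3S,4S,6S)-4-bromo-8-hydroxy-1,5,5,9-tetramethylspiro[5.5]undec-1-en-3-yl 4-nitrobenzoate (C8/C9 diastereomer mixture), via alkylborane 16 (not isolated)
Conditions: BH3·THF (1.1 equiv), THF, 0 °C; then H2O2, NaH2PO4/Na2HPO4 buffer (pH 7), 0 → 23 °C
Reagents that add atoms: hydrogen peroxide, OO
Why: Brown hydroboration–oxidation: the unhindered, electron-rich ring B alkene reacts in preference to the ring A alkene (deactivated by the allylic ester and shielded by the quaternary C6), boron adds to the less substituted C8 so oxygen ends there, and the new C8 and C9 centres are inconsequential because both become sp2 again.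

Step 10
Reactants: 17 (3S,4S,6S)-4-bromo-8-hydroxy-1,5,5,9-tetramethylspiro[5.5]undec-1-en-3-yl 4-nitrobenzoate (C8/C9 diastereomer mixture)
Product: 18 (3S,4S,6S)-4-bromo-1,5,5,9-tetramethyl-8-oxospiro[5.5]undec-1-en-3-yl 4-nitrobenzoate (C9 epimer mixture)
Conditions: Dess–Martin periodinane, CH2Cl2, 23 °C
Reagents that add atoms: none
Why: Dess–Martin oxidation converts the secondary alcohol into the ketone under neutral conditions that spare the ester, the secondary bromide and the ring A alkene.

Step 11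
Reactants: 18 (3S,4S,6S)-4-bromo-1,5,5,9-tetramethyl-8-oxospiro[5.5]undec-1-en-3-yl 4-nitrobenzoate (C9 epimer mixture)
Product: 19 (3S,4S,6S)-4,8-dibromo-1,5,5,9-tetramethylspiro[5.5]undeca-1,8-dien-3-yl 4-nitrobenzoate
Conditions: (PhO)3P, Br2, CH2Cl2, −60 °C; then Et3N, 18, −60 → 23 °C, then 40 °C
Reagents that add atoms: bromine, BrBr
Why: Deoxygenative bromination–elimination of the ketone by the halophosphonium reagent gives the vinyl bromide, and elimination runs toward C9 (Zaitsev, tetrasubstituted alkene) because the C7 hydrogens are neopentyl, which also removes the C9 stereocentre.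

Step 12
Reactants: 19 (3S,4S,6S)-4,8-dibromo-1,5,5,9-tetramethylspiro[5.5]undeca-1,8-dien-3-yl 4-nitrobenzoate
Product: 20 (3S,4S,6S)-4,8-dibromo-1,5,5,9-tetramethylspiro[5.5]undeca-1,8-dien-3-ol
Conditions: K2CO3 (0.2 equiv), MeOH, 0 → 23 °C
Reagents that add atoms: none
Why: Base-catalysed transesterification (methanolysis) removes the activated 4-nitrobenzoate with retention at C3, and the diequatorial trans-bromohydrin cannot easily reach the diaxial geometry needed for epoxide closure.

## Compound list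

1 | 3-ethoxy-5,5-dimethylcyclohex-2-en-1-one | CCOC1=CC(=O)CC(C)(C)C1 | starting material
2 | 4-bromo-2-methylbut-1-ene | C=C(C)CCBr | starting material
3 | lithium 5-ethoxy-3,3-dimethylcyclohexa-1,5-dien-1-olate | [Li]OC1=CC(C)(C)CC(OCC)=C1 | intermediate
4 | racemic 3-ethoxy-5,5-dimethyl-6-(3-methylbut-3-en-1-yl)cyclohex-2-en-1-one | CCOC1=CC(=O)C(CCC(C)=C)C(C)(C)C1 | intermediate
5 | allyl chloroformate (prop-2-en-1-yl carbonochloridate) | C=CCOC(Cl)=O | starting material
6 | lithium 5-ethoxy-3,3-dimethyl-2-(3-methylbut-3-en-1-yl)cyclohexa-1,5-dien-1-olate | [Li]OC1=C(CCC(C)=C)C(C)(C)CC(OCC)=C1 | intermediate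
7 | 5-ethoxy-3,3-dimethyl-2-(3-methylbut-3-en-1-yl)cyclohexa-1,5-dien-1-yl prop-2-en-1-yl carbonate | C=CCOC(=O)OC1=C(CCC(C)=C)C(C)(C)CC(OCC)=C1 | intermediate
8 | (R)-3-ethoxy-5,5-dimethyl-6-(3-methylbut-3-en-1-yl)-6-(prop-2-en-1-yl)cyclohex-2-en-1-one | C=CC[C@@]1(CCC(C)=C)C(=O)C=C(OCC)CC1(C)C | intermediate
9 | (R)-3-ethoxy-5,5,9-trimethylspiro[5.5]undeca-2,8-dien-1-one | CCOC1=CC(=O)[C@]2(CC=C(C)CC2)C(C)(C)C1 | intermediate
10 | lithium (6R)-3-ethoxy-1,5,5,9-tetramethylspiro[5.5]undeca-2,8-dien-1-olate (C1 epimer mixture) | CCOC1=CC(C)(O[Li])[C@]2(CC=C(C)CC2)C(C)(C)C1 | intermediate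
11 | (R)-1,5,5,9-tetramethylspiro[5.5]undeca-1,8-dien-3-one | CC1=CC(=O)CC(C)(C)[C@@]12CC=C(C)CC2 | intermediate
12 | trimethyl{[(6S)-1,5,5,9-tetramethylspiro[5.5]undeca-1,3,8-trien-3-yl]oxy}silane | CC1=CC(O[Si](C)(C)C)=CC(C)(C)[C@@]12CC=C(C)CC2 | intermediate
13 | (4S,6S)-4-bromo-1,5,5,9-tetramethylspiro[5.5]undeca-1,8-dien-3-one | CC1=CC(=O)[C@@H](Br)C(C)(C)[C@@]12CC=C(C)CC2 | intermediate
14 | (3R,4S,6S)-4-bromo-1,5,5,9-tetramethylspiro[5.5]undeca-1,8-dien-3-ol | CC1=C[C@@H](O)[C@@H](Br)C(C)(C)[C@@]12CC=C(C)CC2 | intermediate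
15 | (3S,4S,6S)-4-bromo-1,5,5,9-tetramethylspiro[5.5]undeca-1,8-dien-3-yl 4-nitrobenzoate | CC1=C[C@H](OC(=O)c3ccc(cc3)[N+](=O)[O-])[C@@H](Br)C(C)(C)[C@@]12CC=C(C)CC2 | intermediate
16 | [(3S,4S,6S)-4-bromo-1,5,5,9-tetramethyl-3-(4-nitrobenzoyloxy)spiro[5.5]undec-1-en-8-yl]borane | CC1=C[C@H](OC(=O)c3ccc(cc3)[N+](=O)[O-])[C@@H](Br)C(C)(C)[C@@]12CC(B)C(C)CC2 | intermediate
17 | (3S,4S,6S)-4-bromo-8-hydroxy-1,5,5,9-tetramethylspiro[5.5]undec-1-en-3-yl 4-nitrobenzoate (C8/C9 diastereomer mixture) | CC1=C[C@H](OC(=O)c3ccc(cc3)[N+](=O)[O-])[C@@H](Br)C(C)(C)[C@@]12CC(O)C(C)CC2 | intermediate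
18 | (3S,4S,6S)-4-bromo-1,5,5,9-tetramethyl-8-oxospiro[5.5]undec-1-en-3-yl 4-nitrobenzoate (C9 epimer mixture) | CC1=C[C@H](OC(=O)c3ccc(cc3)[N+](=O)[O-])[C@@H](Br)C(C)(C)[C@@]12CC(=O)C(C)CC2 | intermediate
19 | (3S,4S,6S)-4,8-dibromo-1,5,5,9-tetramethylspiro[5.5]undeca-1,8-dien-3-yl 4-nitrobenzoate | CC1=C[C@H](OC(=O)c3ccc(cc3)[N+](=O)[O-])[C@@H](Br)C(C)(C)[C@@]12CC(Br)=C(C)CC2 | intermediate
20 | (3S,4S,6S)-4,8-dibromo-1,5,5,9-tetramethylspiro[5.5]undeca-1,8-dien-3-ol | CC1=C[C@H](O)[C@@H](Br)C(C)(C)[C@]12CCC(C)=C(Br)C2 | target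

## Step count and risks

Total step count: 12. Longest linear sequence: 12 steps (1 → 20).

The three steps most likely to fail:

Step 6, the C4 configuration. The preference for the (4S) bromide rests on a conformational argument and on equilibration, and the ratio may be modest. The fallback gives up stereocontrol in favour of a separate-and-recycle loop; it sets out from 11 and comes back to the route at 14. The silyl dienol ether from 11 is brominated without equilibration, giving 13 together with (4R,6S)-4-bromo-1,5,5,9-tetramethylspiro[5.5]undeca-1,8-dien-3-one F1. The mixture is reduced with i-Bu2AlH as in step 7, and 14 is separated by chromatography from (3S,4R,6S)-4-bromo-1,5,5,9-tetramethylspiro[5.5]undeca-1,8-dien-3-ol F2. F2 is oxidised with MnO2 back to F1, which is epimerised with DBU and fed through again.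

Step 8, the Mitsunobu inversion. The carbinol is hindered and has an antiperiplanar C4 hydrogen, so elimination to a bromodiene can compete. The fallback replaces substrate-controlled reduction plus SN2 inversion by a reagent-controlled reduction; it sets out from 13 and comes back at 15. Corey–Bakshi–Shibata reduction of 13 (2-methyl-CBS-oxazaborolidine enantiomer as required for the (3S) alcohol, catecholborane, toluene, −78 °C, the alkenyl branch acting as the large group) delivers hydride to the face cis to bromine. This gives (3S,4S,6S)-4-bromo-1,5,5,9-tetramethylspiro[5.5]undeca-1,8-dien-3-ol F3 directly. Acylation with 4-nitrobenzoyl chloride and pyridine then gives 15.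

Step 9, the chemoselective hydroboration. Borane could also attack the ring A alkene, and the resulting β-acyloxy borane would eliminate. The fallback uses an epoxide rearrangement in place of hydroboration; it sets out from 15 and comes back at 18, skipping step 10. mCPBA in CH2Cl2 at 0 °C epoxidises only the electron-rich ring B alkene, giving (3S,4S,6S)-4-bromo-8,9-epoxy-1,5,5,9-tetramethylspiro[5.5]undec-1-en-3-yl 4-nitrobenzoate F4. Meinwald rearrangement with catalytic Bi(OTf)3 in CH2Cl2 at −40 °C (opening at the tertiary C9, 1,2-hydride shift from C8) then gives ketone 18.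

## Further compounds

F1 | step 6 | (4R,6S)-4-bromo-1,5,5,9-tetramethylspiro[5.5]undeca-1,8-dien-3-one | CC1=CC(=O)[C@H](Br)C(C)(C)[C@@]12CC=C(C)CC2
F2 | step 6 | (3S,4R,6S)-4-bromo-1,5,5,9-tetramethylspiro[5.5]undeca-1,8-dien-3-ol | CC1=C[C@H](O)[C@H](Br)C(C)(C)[C@@]12CC=C(C)CC2
F3 | step 8 | (3S,4S,6S)-4-bromo-1,5,5,9-tetramethylspiro[5.5]undeca-1,8-dien-3-ol | CC1=C[C@H](O)[C@@H](Br)C(C)(C)[C@@]12CC=C(C)CC2
F4 | step 9 | (3S,4S,6S)-4-bromo-8,9-epoxy-1,5,5,9-tetramethylspiro[5.5]undec-1-en-3-yl 4-nitrobenzoate | CC1=C[C@H](OC(=O)c3ccc(cc3)[N+](=O)[O-])[C@@H](Br)C(C)(C)[C@@]12CC4OC4(C)CC2
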